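**Retrosynthetic overview**
- The only ring that is built is the cyclohexanone ring. It is closed last, at C1–C8a, by a light-driven acylation of a 2-substituted 1,4-benzoquinone by its own ω-aldehyde. Removal of one acetate then gives the target.
- The quinone–aldehyde comes from a p-methoxyphenol/primary alcohol by one double oxidation, and that compound comes from an allyl benzyl ether by hydrogenation.
- The diarylmethine centre (C4–C4a bond) is set by a syn-SN2′ allyl–aryl coupling of an (R)-allylic acetate with an arylboronic acid. This is a 1,3-chirality transfer, and the old C–O stereocentre ends as a CH2 group.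
- The (R)-allylic acetate comes from a Heck arylation (C4–naphthyl bond) of (R)-1-(benzyloxy)but-3-en-2-yl acetate, which is made from (R)-benzyl glycidyl ether.
- The naphthalene and the benzenoid ring are bought.

Assumption: compounds 1, 4 and 8 are taken as catalogue items, and 4 is the only chiral purchase. The target is (S) at C4 (CIP order: C4a > naphthyl > CH2 > H).

**Step 1**
Reactants: 1 5-methoxynaphthalen-1-ol
Product: 3 4-iodo-5-methoxynaphthalen-1-yl acetate, via 4-iodo-5-methoxynaphthalen-1-ol 2 (not isolated)
Conditions: NIS (1.05 equiv), MeCN, −20 → 0 °C, dark; then Ac2O (1.5 equiv), pyridine (co-solvent), 0 °C → rt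
Reagents that add atoms: N-iodosuccinimide O=C1CCC(=O)N1I; acetic anhydride CC(=O)OC(C)=O
Why: Electrophilic aromatic iodination goes para to the free OH, which is the strongest donor (NIS/MeCN is para-selective), and O-acetylation in the same flask stabilises the sensitive iodonaphthol and lowers the donor strength of the naphthalene for steps 6 and 7; no stereocentre is involved.

**Step 2**
Reactants: 4 (R)-benzyl glycidyl ether
Product: 6 (2R)-1-(benzyloxy)but-3-en-2-yl acetate, via lithium (2R)-1-(benzyloxy)but-3-en-2-olate 5 (not isolated)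
Conditions: Me3S+ I− (3 equiv), n-BuLi (2.9 equiv), THF, −10 °C → rt; then Ac2O (4 equiv), 0 °C
Reagents that add atoms: trimethylsulfonium iodide C[S+](C)C.[I-]; acetic anhydride CC(=O)OC(C)=O
Why: This is the sulfonium-ylide (Corey–Chaykovsky reagent) one-carbon homologation of a terminal epoxide to an allylic alcohol, in which the ylide opens the CH2 terminus and a second equivalent eliminates Me2S; the C–O bond at the bought stereocentre is never broken, so (R) is retained, and the alkoxide is trapped as the acetate.

**Step 3**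
Reactants: 3 4-iodo-5-methoxynaphthalen-1-yl acetate; 6 (2R)-1-(benzyloxy)but-3-en-2-yl acetate
Product: 7 4-[(1E,3R)-3-(acetyloxy)-4-(benzyloxy)but-1-en-1-yl]-5-methoxynaphthalen-1-yl acetate
Conditions: Pd(OAc)2 (5 mol %), Ag2CO3 (0.6 equiv), toluene, 80 °C, dark
Reagents that add atoms: none
Why: A ligand-free, silver-promoted Mizoroki–Heck arylation of the terminal alkene ends by β-hydride elimination and keeps the allylic ester; the fast-reacting aryl iodide and the halide-free cationic pathway leave little Pd(0) to ionise the acetate, so the stereocentre is untouched and the alkene is E.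

**Step 4**
Reactants: 7 4-[(1E,3R)-3-(acetyloxy)-4-(benzyloxy)but-1-en-1-yl]-5-methoxynaphthalen-1-yl acetate; 8 (2-hydroxy-5-methoxyphenyl)boronic acid
Product: 9 4-[(1S,2E)-4-(benzyloxy)-1-(2-hydroxy-5-methoxyphenyl)but-2-en-1-yl]-5-methoxynaphthalen-1-yl acetate
Conditions: Pd(OAc)2 (10 mol %), 1,10-phenanthroline (12 mol %), AgSbF6 (10 mol %), 8 (2 equiv), ClCH2CH2Cl, 60 °C
Reagents that add atoms: none
Why: In this Pd(II)-catalysed γ-selective, stereospecific allyl–aryl coupling the acetate carbonyl steers the cationic aryl–Pd to its own alkene face, and syn-carbopalladation followed by syn β-acetoxy elimination from the H-eclipsed conformer gives the E-alkene and transfers (R)-C–O to (S)-C–aryl (syn-SN2′) with only achiral ligands.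

**Step 5**
Reactants: 9 4-[(1S,2E)-4-(benzyloxy)-1-(2-hydroxy-5-methoxyphenyl)but-2-en-1-yl]-5-methoxynaphthalen-1-yl acetate
Product: 11 4-[(1S)-4-hydroxy-1-(2-hydroxy-5-methoxyphenyl)butyl]-5-methoxynaphthalen-1-yl acetate, via 4-[(1S)-4-(benzyloxy)-1-(2-hydroxy-5-methoxyphenyl)butyl]-5-methoxynaphthalen-1-yl acetate 10 (not isolated)
Conditions: H2 (1 atm), PtO2 (3 mol %), EtOAc, rt; then Pd(OH)2/C and EtOH added, H2 (1 atm), rt
Reagents that add atoms: none
Why: Catalytic hydrogenation on Pt comes first because Pt saturates the alkene with little double-bond migration (migration into conjugation with the two aryl groups would erase C4), and hydrogenolysis of the benzyl ether on Pearlman's catalyst follows; the aryl acetate, the methyl ethers and the stereocentre are unaffected.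

**Step 6**
Reactants: 11 4-[(1S)-4-hydroxy-1-(2-hydroxy-5-methoxyphenyl)butyl]-5-methoxynaphthalen-1-yl acetate
Product: 13 4-[(1S)-1-(3,6-dioxocyclohexa-1,4-dien-1-yl)-4-oxobutyl]-5-methoxynaphthalen-1-yl acetate, via 4-[(1S)-1-(3,6-dioxocyclohexa-1,4-dien-1-yl)-4-hydroxybutyl]-5-methoxynaphthalen-1-yl acetate 12 (not isolated)
Conditions: PhI(OAc)2 (2.2 equiv), TEMPO (10 mol %), CH2Cl2–H2O 50:1, 0 °C → rt; used at once
Reagents that add atoms: water O
Why: Hypervalent-iodine oxidative demethylation turns the p-methoxyphenol into the p-quinone (water attacks the OMe-bearing carbon and MeOH leaves), and the TEMPO/PhI(OAc)2 oxidation stops at the aldehyde in nearly dry CH2Cl2; the naphthyl methyl ether and acetate do not react with PhI(OAc)2 without acid activation, and the base-free medium keeps C4–H in place.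

**Step 7**
Reactants: 13 4-[(1S)-1-(3,6-dioxocyclohexa-1,4-dien-1-yl)-4-oxobutyl]-5-methoxynaphthalen-1-yl acetate
Product: 15 (4S)-5,8-dihydroxy-4-(4-hydroxy-8-methoxynaphthalen-1-yl)-3,4-dihydronaphthalen-1(2H)-one, via 4-[(1S)-5,8-dihydroxy-4-oxo-1,2,3,4-tetrahydronaphthalen-1-yl]-5-methoxynaphthalen-1-yl acetate 14 (not isolated)
Conditions: hν (450 nm LED), degassed benzene (2 mM), 20 °C; evaporate; then p-TsOH·H2O (10 mol %), MeOH, 45 °C, Ar
Reagents that add atoms: none
Why: Proposed new method: a ring-closing photo-Friedel–Crafts acylation of a quinone by its own tethered aldehyde, in which 450 nm light populates only the n,π* triplet of the quinone, the C5 carbonyl oxygen abstracts the formyl H (the weakest accessible C–H, about 88 kcal/mol, through an eight-membered transition state), and the acyl/semiquinone biradical carries spin at C8a (ortho to the phenoxyl oxygen), the only ring carbon the tether can reach, so collapse closes the six-membered ketone and enolisation gives the acylhydroquinone with no reagent and no net redox change; C4–H stays because abstraction by the adjacent carbonyl would need a strained five-membered transition state, and electron-transfer quenching by the naphthalene is held back by its O-acetyl group and the non-polar solvent, so the stereocentre is carried through; the closest known reaction type is the intermolecular photoacylation of 1,4-quinones with aldehydes (Klinger–Kolvenbach/Kraus type), which has not been shown in ring-closing form next to a diarylmethine; the methanolysis that follows is an ordinary acid-catalysed transesterification.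

**Compound list**
1 | 5-methoxynaphthalen-1-ol | COc1cccc2c(O)cccc12 | starting material
2 | 4-iodo-5-methoxynaphthalen-1-ol | COc1cccc2c(O)ccc(I)c12 | intermediate
3 | 4-iodo-5-methoxynaphthalen-1-yl acetate | COc1cccc2c(OC(C)=O)ccc(I)c12 | intermediate
4 | (R)-benzyl glycidyl ether | C1O[C@H]1COCc1ccccc1 | starting material
5 | lithium (2R)-1-(benzyloxy)but-3-en-2-olate | C=C[C@@H]([O-])COCc1ccccc1.[Li+] | intermediate
6 | (2R)-1-(benzyloxy)but-3-en-2-yl acetate | C=C[C@@H](OC(C)=O)COCc1ccccc1 | intermediate
7 | 4-[(1E,3R)-3-(acetyloxy)-4-(benzyloxy)but-1-en-1-yl]-5-methoxynaphthalen-1-yl acetate | COc1cccc2c(OC(C)=O)ccc(/C=C/[C@@H](OC(C)=O)COCc3ccccc3)c12 | intermediate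
8 | (2-hydroxy-5-methoxyphenyl)boronic acid | OB(O)c1cc(OC)ccc1O | starting material
9 | 4-[(1S,2E)-4-(benzyloxy)-1-(2-hydroxy-5-methoxyphenyl)but-2-en-1-yl]-5-methoxynaphthalen-1-yl acetate | COc1cccc2c(OC(C)=O)ccc([C@H](/C=C/COCc3ccccc3)c3cc(OC)ccc3O)c12 | intermediate
10 | 4-[(1S)-4-(benzyloxy)-1-(2-hydroxy-5-methoxyphenyl)butyl]-5-methoxynaphthalen-1-yl acetate | COc1cccc2c(OC(C)=O)ccc([C@H](CCCOCc3ccccc3)c3cc(OC)ccc3O)c12 | intermediate
11 | 4-[(1S)-4-hydroxy-1-(2-hydroxy-5-methoxyphenyl)butyl]-5-methoxynaphthalen-1-yl acetate | COc1cccc2c(OC(C)=O)ccc([C@H](CCCO)c3cc(OC)ccc3O)c12 | intermediate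
12 | 4-[(1S)-1-(3,6-dioxocyclohexa-1,4-dien-1-yl)-4-hydroxybutyl]-5-methoxynaphthalen-1-yl acetate | COc1cccc2c(OC(C)=O)ccc([C@H](CCCO)C3=CC(=O)C=CC3=O)c12 | intermediate
13 | 4-[(1S)-1-(3,6-dioxocyclohexa-1,4-dien-1-yl)-4-oxobutyl]-5-methoxynaphthalen-1-yl acetate | COc1cccc2c(OC(C)=O)ccc([C@H](CCC=O)C3=CC(=O)C=CC3=O)c12 | intermediate
14 | 4-[(1S)-5,8-dihydroxy-4-oxo-1,2,3,4-tetrahydronaphthalen-1-yl]-5-methoxynaphthalen-1-yl acetate | COc1cccc2c(OC(C)=O)ccc([C@@H]3CCC(=O)c4c(O)ccc(O)c43)c12 | intermediate
15 | (4S)-5,8-dihydroxy-4-(4-hydroxy-8-methoxynaphthalen-1-yl)-3,4-dihydronaphthalen-1(2H)-one | COc1cccc2c(O)ccc([C@@H]3CCC(=O)c4c(O)ccc(O)c43)c12 | target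

**Total step count:** 7.
**Longest linear sequence:** 6 (steps 1 or 2, then 3, 4, 5, 6, 7).

**Steps most likely to fail**

*Step 7 (the proposed new step).*
- Risks: the excited quinone may be quenched by the neighbouring naphthalene, the C3–H may be abstracted instead of the formyl H, or the biradical may collapse at oxygen.
- Fallback with known polar chemistry, setting out from 13 and returning at 14. Pinnick oxidation (NaClO2, NaH2PO4, 2-methyl-2-butene, t-BuOH–H2O) gives (4S)-4-[4-(acetyloxy)-8-methoxynaphthalen-1-yl]-4-(3,6-dioxocyclohexa-1,4-dien-1-yl)butanoic acid F1. Aqueous Na2S2O4 in EtOAc reduces the quinone to (4S)-4-[4-(acetyloxy)-8-methoxynaphthalen-1-yl]-4-(2,5-dihydroxyphenyl)butanoic acid F2. Intramolecular Friedel–Crafts acylation (Eaton's reagent, 20 °C) ortho to the C8 hydroxyl then closes the tetralone to 14, which is deacetylated as in step 7.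

*Step 4.*
- Risks: the aryl group must be placed on the carbon that already carries the peri-methoxynaphthyl group, against the usual styrene insertion sense, and boronic acid 8 can protodeboronate.
- Fallback by a sigmatropic route, setting out from 7 and returning at 9. Pd(0)-catalysed allylic etherification with 4-methoxyphenol (Pd2(dba)3, dppf, THF, rt) proceeds by double inversion, so with net retention, and attacks the carbon remote from the naphthyl group. It gives 4-[(1E,3R)-4-(benzyloxy)-3-(4-methoxyphenoxy)but-1-en-1-yl]-5-methoxynaphthalen-1-yl acetate F3. A suprafacial, chair-like aromatic Claisen rearrangement (Eu(fod)3, toluene, 110 °C, or PhNEt2, 180 °C) delivers the ortho carbon to the same face that the oxygen leaves and gives 9 directly.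

*Step 3.*
- Risks: β-acetoxy elimination may win over β-hydride elimination, transient Pd(0) may ionise or racemise acetate 6, and insertion of the hindered aryl group may be slow.
- Fallback that keeps palladium away from the allylic acetate, setting out from 3 and returning at 7. Stille vinylation (tributyl(vinyl)stannane, Pd(PPh3)4, toluene, 90 °C) gives 4-ethenyl-5-methoxynaphthalen-1-yl acetate F4. E-selective cross-metathesis of F4 with 6 (Hoveyda–Grubbs II, CH2Cl2, 40 °C) gives 7 with the stereocentre untouched.

**Further compounds**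
F1 | step 7 | (4S)-4-[4-(acetyloxy)-8-methoxynaphthalen-1-yl]-4-(3,6-dioxocyclohexa-1,4-dien-1-yl)butanoic acid | COc1cccc2c(OC(C)=O)ccc([C@H](CCC(=O)O)C3=CC(=O)C=CC3=O)c12
F2 | step 7 | (4S)-4-[4-(acetyloxy)-8-methoxynaphthalen-1-yl]-4-(2,5-dihydroxyphenyl)butanoic acid | COc1cccc2c(OC(C)=O)ccc([C@H](CCC(=O)O)c3cc(O)ccc3O)c12
F3 | step 4 | 4-[(1E,3R)-4-(benzyloxy)-3-(4-methoxyphenoxy)but-1-en-1-yl]-5-methoxynaphthalen-1-yl acetate | COc1cccc2c(OC(C)=O)ccc(/C=C/[C@@H](Oc3ccc(OC)cc3)COCc3ccccc3)c12
F4 | step 3 | 4-ethenyl-5-methoxynaphthalen-1-yl acetate | COc1cccc2c(OC(C)=O)ccc(C=C)c12
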